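Ring B of the target (C4a, C5, C6, C7, C8, C8a), with its C5 ketone, C6 ester, C6=C7 double bond and C8 methylene, is the keto tautomer of a cyclohexa-1,3-dienol. That dienol is a 4-hydroxy-2-pyrone that has taken up a vinyl group and lost CO2. The route therefore rests on disconnecting C4a–C8a and C7–C8 together. The key step is a thermal intramolecular inverse-demand Diels–Alder reaction, followed in the same flask by CO2 extrusion and ketonisation. It closes both carbocycles and sets C8a and C4a. Its precursor is monocyclic: a fully substituted pyrone whose C3 carries a (Z)-skipped-diene chain holding the C4 and C1 stereocentres and a terminal vinyl group.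

Key step: step 8

Assumption: locants C1–C8a follow the hexahydronaphthalene numbering of the target (C1, C4, C6 ester-bearing; C2, C7 hexadecyl-bearing; C5 ketone; C8 methylene; C4a/C8a ring fusion). In the two catalytic asymmetric steps the ligand enantiomer is the one that delivers the drawn configuration.

Step 1
Reactants: 1 methyl acetoacetate; 2 1-bromopentadecane
Product: 3 methyl 3-oxononadecanoate
Conditions: NaH, THF, 0 °C; n-BuLi, 0 °C; 2, 0 °C to rt; aq HCl
Reagents that add atoms: none
Why: γ-Alkylation of a β-keto ester dianion, in which only the more basic terminal carbanion attacks the primary bromide (SN2), should place the C16 chain next to the ketone; no stereocentre is formed.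

Step 2
Reactants: 4 (Z)-but-2-ene-1,4-diol
Product: 5 (Z)-4-[(tert-butyldiphenylsilyl)oxy]but-2-en-1-ol
Conditions: NaH (1 equiv), THF, 0 °C to rt; TBDPSCl (1 equiv)
Reagents that add atoms: tert-butyl(chloro)diphenylsilane, CC(C)(C)[Si](Cl)(c1ccccc1)c1ccccc1
Why: Monosilylation of a symmetrical diol through its sparingly soluble monosodium alkoxide should give the mono-ether, and the acid-tolerant TBDPS group is chosen to survive step 7.

Step 3
Reactants: 5 (Z)-4-[(tert-butyldiphenylsilyl)oxy]but-2-en-1-ol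
Product: 6 (Z)-4-[(tert-butyldiphenylsilyl)oxy]but-2-en-1-yl diethyl phosphate
Conditions: ClP(O)(OEt)2, Et3N, DMAP (cat.), CH2Cl2, 0 °C
Reagents that add atoms: diethyl chlorophosphate, CCOP(=O)(Cl)OCC
Why: O-Phosphorylation of the primary allylic alcohol installs the leaving group used in copper-catalysed SN2′ substitution and leaves the alkene geometry unchanged.

Step 4
Reactants: 7 1-octadecyne; 6 (Z)-4-[(tert-butyldiphenylsilyl)oxy]but-2-en-1-yl diethyl phosphate
Product: 8 tert-butyl{[(2S,3Z)-2-ethenyl-3-[(4,4,5,5-tetramethyl-1,3,2-dioxaborolan-2-yl)methylidene]nonadecyl]oxy}diphenylsilane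
Conditions: CuCl (5 mol %), chiral sulfonate-bearing imidazolinium salt (NHC precursor, 5.5 mol %), NaOt-Bu (1.5 equiv), B2pin2 (1.1 equiv), THF, 22 °C
Reagents that add atoms: bis(pinacolato)diboron, CC1(C)OB(OC1(C)C)B1OC(C)(C)C(C)(C)O1
Why: In this copper-catalysed three-component allylboration of a terminal alkyne, syn-borylcupration puts boron on the terminal carbon and copper on the internal one, which fixes the Z geometry (boron cis to the new branch), and the NHC-controlled SN2′ attack on the phosphate sets the future C1 stereocentre (S) and liberates the vinyl group.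

Step 5
Reactants: 9 di-tert-butyl malonate; 10 methyl glyoxylate
Product: 12 1,1-di-tert-butyl 2-methyl ethene-1,1,2-tricarboxylate, via aldol adduct 11 (not isolated)
Conditions: Et3N (cat.), CH2Cl2, rt; then MsCl, Et3N (2.2 equiv), 0 °C
Reagents that add atoms: none
Why: A Knoevenagel condensation run as aldol addition followed by mesylation and E1cB elimination should give the triester acceptor under mild conditions that spare the tert-butyl esters; no stereocentre or alkene isomer is possible.

Step 6
Reactants: 8 alkenylboronate (2S,3Z); 12 1,1-di-tert-butyl 2-methyl ethene-1,1,2-tricarboxylate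
Product: 13 1,1-di-tert-butyl 2-methyl (2R,3Z,5S)-5-{[(tert-butyldiphenylsilyl)oxy]methyl}-4-hexadecylhepta-3,6-diene-1,1,2-tricarboxylate
Conditions: [RhCl(C2H4)2]2 (2.5 mol %), Ph-bod* (5.5 mol %), K3PO4 (0.5 equiv), dioxane/H2O (10:1), 40 °C
Reagents that add atoms: none
Why: In this Hayashi–Miyaura rhodium/chiral-diene 1,4-addition the alkenyl group is transferred with retention of the Z geometry to the carbon β to the geminal diester (the carbon that bears the methyl ester), and the diene ligand selects the enantioface and so sets the future C4 (R), remote from the existing centre.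

Step 7
Reactants: 13 triester (2R,3Z,5S); 3 methyl 3-oxononadecanoate
Product: 15 methyl 3-[(2R,3Z,5S)-5-{[(tert-butyldiphenylsilyl)oxy]methyl}-4-hexadecyl-1-methoxy-1-oxohepta-3,6-dien-2-yl]-6-hexadecyl-4-hydroxy-2-oxo-2H-pyran-5-carboxylate, via malonyl dichloride 14 (not isolated)
Conditions: SOCl2 (excess), H2O (cat.), 23 °C; evaporate; 3, PhMe, 70 °C
Reagents that add atoms: none
Why: Thionyl chloride converts tert-butyl esters, but not methyl esters, into acid chlorides, and a substituted malonyl dichloride condenses with a β-keto ester by C-acylation then enol O-acylation (malonyl chloride pyrone annulation) to the 4-hydroxy-2-pyrone-5-carboxylate under acidic conditions that should not touch the two stereocentres.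

Step 8
Reactants: 15 pyrone (2R,3Z,5S)
Product: 18 dimethyl (1S,4R,4aS,8aS)-1-{[(tert-butyldiphenylsilyl)oxy]methyl}-2,7-dihexadecyl-5-oxo-1,4,4a,5,8,8a-hexahydronaphthalene-4,6-dicarboxylate, via bridged lactone 16 (not isolated), via ring-fusion dienol 17 (not isolated)
Conditions: PhMe (0.005 M, degassed), BHT (cat.), sealed tube, 150 °C
Reagents that add atoms: none
Why: On heating, the electron-poor pyrone (diene C3=C4–C5=C6, LUMO lowered by the C5 ester and the lactone carbonyl) should add the unactivated vinyl group in a concerted, asynchronous π4s+π2s cycloaddition to bridged lactone 16, which loses CO2 by retro-[4+2] to dienol 17, and 17 ketonises to 18. The closest known reaction type is the intramolecular Diels–Alder reaction of 2-pyrones with tethered unactivated alkenes followed by thermal decarboxylation to cyclohexadienes, and 5-carboalkoxy-2-pyrones add 1-alkenes intermolecularly with the same orientation. Ring B closes as the six-membered [4+2] ring (pyrone C3 to the vinyl CH, pyrone C6 to the vinyl CH2), and ring A closes at the same moment as the six-membered tether ring of a type-1, fused-mode intramolecular cycloaddition whose Z-alkene already holds both ends cis. C8a is controlled by the two tether stereocentres: in the bicyclo[2.2.2] transition state the vinyl CH2 must lie anti to the C4–C4a bond, hence equatorial on the nascent half-chair of ring A, and only the drawn vinyl face lets the C4 ester and the C1 CH2OSi group both sit pseudo-equatorial, whereas the other face puts the C1 group 1,3-diaxial to a pyrone bridge. C4a is quaternary in 16, planar in 17 and is finally set by kinetic ketonisation, the proton arriving on the face that carries H-4 and H-8a, anti to the C4 ester, which gives the cis ring fusion. The step needs regio- and chemoselectivity: the four-atom tether lets only CH reach C3 and CH2 reach C6, which is also the electronically matched pairing (nucleophilic alkene terminus to the most electrophilic pyrone carbon), and the trisubstituted alkene sits too close to the pyrone to compete.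

Step 9
Reactants: 18 silyl ether (1S,4R,4aS,8aS)
Product: 19 dimethyl (1S,4R,4aS,8aS)-2,7-dihexadecyl-1-(hydroxymethyl)-5-oxo-1,4,4a,5,8,8a-hexahydronaphthalene-4,6-dicarboxylate
Conditions: HF·pyridine, pyridine/THF, 0 °C to rt
Reagents that add atoms: none
Why: Fluoride-mediated desilylation in a buffered, weakly acidic medium should free the primary alcohol without enolising C4a or C4 and without moving the C2=C3 double bond.

Step 10
Reactants: 19 primary alcohol (1S,4R,4aS,8aS)
Product: 20 (1S,4R,4aS,8aR)-2,7-dihexadecyl-4,6-bis(methoxycarbonyl)-5-oxo-1,4,4a,5,8,8a-hexahydronaphthalene-1-carboxylic acid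
Conditions: TEMPO (cat.), PhI(OAc)2 (2.2 equiv), MeCN/H2O (1:1), rt
Reagents that add atoms: water, O
Why: Oxoammonium (TEMPO)-catalysed oxidation takes the alcohol through the aldehyde hydrate to the acid in a weakly acidic medium, which should keep the short-lived β,γ-unsaturated aldehyde from epimerising at C1 or conjugating.

Step 11
Reactants: 20 carboxylic acid (1S,4R,4aS,8aR)
Product: 21 trimethyl (1S,4R,4aS,8aR)-2,7-dihexadecyl-5-oxo-1,4,4a,5,8,8a-hexahydronaphthalene-1,4,6-tricarboxylate (target)
Conditions: TMSCHN2, PhMe/MeOH (4:1), 0 °C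
Reagents that add atoms: (trimethylsilyl)diazomethane, C[Si](C)(C)C=[N+]=[N-]
Why: Diazoalkane esterification alkylates the carboxylate oxygen under neutral conditions, so none of the four stereocentres and neither double bond is disturbed.

Compound list
1 | methyl acetoacetate | CC(=O)CC(=O)OC | starting material
2 | 1-bromopentadecane | CCCCCCCCCCCCCCCBr | starting material
3 | methyl 3-oxononadecanoate | CCCCCCCCCCCCCCCCC(=O)CC(=O)OC | intermediate
4 | (Z)-but-2-ene-1,4-diol | OC/C=C\CO | starting material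
5 | (Z)-4-[(tert-butyldiphenylsilyl)oxy]but-2-en-1-ol | OC/C=C\CO[Si](c1ccccc1)(c1ccccc1)C(C)(C)C | intermediate
6 | (Z)-4-[(tert-butyldiphenylsilyl)oxy]but-2-en-1-yl diethyl phosphate | CCOP(=O)(OCC)OC/C=C\CO[Si](c1ccccc1)(c1ccccc1)C(C)(C)C | intermediate
7 | 1-octadecyne | CCCCCCCCCCCCCCCCC#C | starting material
8 | tert-butyl{[(2S,3Z)-2-ethenyl-3-[(4,4,5,5-tetramethyl-1,3,2-dioxaborolan-2-yl)methylidene]nonadecyl]oxy}diphenylsilane | CCCCCCCCCCCCCCCC/C(=C/B1OC(C)(C)C(C)(C)O1)[C@@H](CO[Si](c1ccccc1)(c1ccccc1)C(C)(C)C)C=C | intermediate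
9 | di-tert-butyl malonate | CC(C)(C)OC(=O)CC(=O)OC(C)(C)C | starting material
10 | methyl glyoxylate | COC(=O)C=O | starting material
11 | 1,1-di-tert-butyl 2-methyl 2-hydroxyethane-1,1,2-tricarboxylate (racemic aldol adduct) | COC(=O)C(O)C(C(=O)OC(C)(C)C)C(=O)OC(C)(C)C | intermediate
12 | 1,1-di-tert-butyl 2-methyl ethene-1,1,2-tricarboxylate | COC(=O)C=C(C(=O)OC(C)(C)C)C(=O)OC(C)(C)C | intermediate
13 | 1,1-di-tert-butyl 2-methyl (2R,3Z,5S)-5-{[(tert-butyldiphenylsilyl)oxy]methyl}-4-hexadecylhepta-3,6-diene-1,1,2-tricarboxylate | CCCCCCCCCCCCCCCC/C(=C/[C@@H](C(=O)OC)C(C(=O)OC(C)(C)C)C(=O)OC(C)(C)C)[C@@H](CO[Si](c1ccccc1)(c1ccccc1)C(C)(C)C)C=C | intermediate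
14 | methyl (2R,3Z,5S)-5-{[(tert-butyldiphenylsilyl)oxy]methyl}-2-(1,3-dichloro-1,3-dioxopropan-2-yl)-4-hexadecylhepta-3,6-dienoate | CCCCCCCCCCCCCCCC/C(=C/[C@@H](C(=O)OC)C(C(=O)Cl)C(=O)Cl)[C@@H](CO[Si](c1ccccc1)(c1ccccc1)C(C)(C)C)C=C | intermediate
15 | methyl 3-[(2R,3Z,5S)-5-{[(tert-butyldiphenylsilyl)oxy]methyl}-4-hexadecyl-1-methoxy-1-oxohepta-3,6-dien-2-yl]-6-hexadecyl-4-hydroxy-2-oxo-2H-pyran-5-carboxylate | CCCCCCCCCCCCCCCC/C(=C/[C@@H](C(=O)OC)C1=C(O)C(C(=O)OC)=C(CCCCCCCCCCCCCCCC)OC1=O)[C@@H](CO[Si](c1ccccc1)(c1ccccc1)C(C)(C)C)C=C | intermediate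
16 | bridged lactone cycloadduct: decalin skeleton of 18 with a C5 enol (C5=C6) and a –C(=O)–O– bridge from C4a (carbonyl end) to C7 (oxygen end) on the ring-B face that carries H-8a; C1, C4 and C8a as in 18 | CCCCCCCCCCCCCCCCC1=C[C@@H](C(=O)OC)[C@@]2(C(=O)O3)C(O)=C(C(=O)OC)[C@@]3(CCCCCCCCCCCCCCCC)C[C@H]2[C@@H]1CO[Si](c1ccccc1)(c1ccccc1)C(C)(C)C | intermediate
17 | dimethyl (1S,4R,8aS)-1-{[(tert-butyldiphenylsilyl)oxy]methyl}-2,7-dihexadecyl-5-hydroxy-1,4,8,8a-tetrahydronaphthalene-4,6-dicarboxylate (C4a=C5 dienol) | CCCCCCCCCCCCCCCCC1=C[C@@H](C(=O)OC)C2=C(O)C(C(=O)OC)=C(CCCCCCCCCCCCCCCC)C[C@H]2[C@@H]1CO[Si](c1ccccc1)(c1ccccc1)C(C)(C)C | intermediate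
18 | dimethyl (1S,4R,4aS,8aS)-1-{[(tert-butyldiphenylsilyl)oxy]methyl}-2,7-dihexadecyl-5-oxo-1,4,4a,5,8,8a-hexahydronaphthalene-4,6-dicarboxylate | CCCCCCCCCCCCCCCCC1=C[C@@H](C(=O)OC)[C@H]2C(=O)C(C(=O)OC)=C(CCCCCCCCCCCCCCCC)C[C@H]2[C@@H]1CO[Si](c1ccccc1)(c1ccccc1)C(C)(C)C | intermediate
19 | dimethyl (1S,4R,4aS,8aS)-2,7-dihexadecyl-1-(hydroxymethyl)-5-oxo-1,4,4a,5,8,8a-hexahydronaphthalene-4,6-dicarboxylate | CCCCCCCCCCCCCCCCC1=C[C@@H](C(=O)OC)[C@H]2C(=O)C(C(=O)OC)=C(CCCCCCCCCCCCCCCC)C[C@H]2[C@@H]1CO | intermediate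
20 | (1S,4R,4aS,8aR)-2,7-dihexadecyl-4,6-bis(methoxycarbonyl)-5-oxo-1,4,4a,5,8,8a-hexahydronaphthalene-1-carboxylic acid | CCCCCCCCCCCCCCCCC1=C[C@@H](C(=O)OC)[C@H]2C(=O)C(C(=O)OC)=C(CCCCCCCCCCCCCCCC)C[C@H]2[C@@H]1C(=O)O | intermediate
21 | trimethyl (1S,4R,4aS,8aR)-2,7-dihexadecyl-5-oxo-1,4,4a,5,8,8a-hexahydronaphthalene-1,4,6-tricarboxylate | CCCCCCCCCCCCCCCCC1=C[C@@H](C(=O)OC)[C@H]2C(=O)C(C(=O)OC)=C(CCCCCCCCCCCCCCCC)C[C@H]2[C@@H]1C(=O)OC | target

Total step count: 11.
Longest linear sequence: 9 steps (4 → 5 → 6 → 8 → 13 → 15 → 18 → 19 → 20 → 21; steps 2, 3, 4, 6, 7, 8, 9, 10, 11).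

Steps most likely to fail

Step 8. At 150 °C the free 4-hydroxyl may lactonise onto the neighbouring C4 ester. The acidic pyrone may move the skipped-diene double bond. Proton delivery to C4a in the hot, unbuffered medium may be unselective. The fallback sets out from 15 and separates cycloaddition from ketonisation. Mitsunobu O-methylation (MeOH, PPh3, DIAD, THF, 0 °C) should give the 4-methoxy-2-pyrone F1. The same thermal cycloaddition and CO2 loss then stops at the isolable methyl dienol ether F2. Hydrolysis of F2 with dilute aqueous acid in THF at 0 °C protonates C4a under kinetic control and comes back to the route at 18.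

Step 6. The β,β-disubstituted alkenylboronate may transmetalate slowly and protodeboronate. The very electrophilic triester may hydrate or oligomerise in aqueous base. Facial control may be weak. The fallback sets out from 8 and changes both the metal and the catalyst class. Iodo-deboronation with retention (NaOH, I2, THF, 0 °C) gives the alkenyl iodide F3. Iodine–lithium exchange (t-BuLi, Et2O, −78 °C), transmetalation to the dimethylalane (Me2AlCl) and copper(I)/chiral phosphoramidite-catalysed conjugate addition to 12 under anhydrous conditions at −30 °C come back to the route at 13.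

Step 7. Hydrogen chloride may erode the silyl ether or add to the trisubstituted alkene. The chlorocarbonyl ketene derived from 14 may undergo an intramolecular [2+2] reaction with the vinyl group. O-acylation may compete with C-acylation. The fallback sets out from 13 and avoids acid chlorides altogether. Trifluoroacetic acid in CH2Cl2 cleaves the tert-butyl esters to the substituted malonic acid F4. Carbodiimide coupling with 2,4,6-trichlorophenol at 0 °C gives the active bis(2,4,6-trichlorophenyl) malonate F5. Chloride-free thermal condensation of F5 with 3 in bromobenzene at 150 °C comes back to the route at 15.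

Further compounds
F1 | step 8 | methyl 3-[(2R,3Z,5S)-5-{[(tert-butyldiphenylsilyl)oxy]methyl}-4-hexadecyl-1-methoxy-1-oxohepta-3,6-dien-2-yl]-6-hexadecyl-4-methoxy-2-oxo-2H-pyran-5-carboxylate | CCCCCCCCCCCCCCCC/C(=C/[C@@H](C(=O)OC)C1=C(OC)C(C(=O)OC)=C(CCCCCCCCCCCCCCCC)OC1=O)[C@@H](CO[Si](c1ccccc1)(c1ccccc1)C(C)(C)C)C=C
F2 | step 8 | dimethyl (1S,4R,8aS)-1-{[(tert-butyldiphenylsilyl)oxy]methyl}-2,7-dihexadecyl-5-methoxy-1,4,8,8a-tetrahydronaphthalene-4,6-dicarboxylate | CCCCCCCCCCCCCCCCC1=C[C@@H](C(=O)OC)C2=C(OC)C(C(=O)OC)=C(CCCCCCCCCCCCCCCC)C[C@H]2[C@@H]1CO[Si](c1ccccc1)(c1ccccc1)C(C)(C)C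
F3 | step 6 | tert-butyl{[(2S,3Z)-2-ethenyl-3-(iodomethylidene)nonadecyl]oxy}diphenylsilane | CCCCCCCCCCCCCCCC/C(=C/I)[C@@H](CO[Si](c1ccccc1)(c1ccccc1)C(C)(C)C)C=C
F4 | step 7 | 2-[(2R,3Z,5S)-5-{[(tert-butyldiphenylsilyl)oxy]methyl}-4-hexadecyl-1-methoxy-1-oxohepta-3,6-dien-2-yl]propanedioic acid | CCCCCCCCCCCCCCCC/C(=C/[C@@H](C(=O)OC)C(C(=O)O)C(=O)O)[C@@H](CO[Si](c1ccccc1)(c1ccccc1)C(C)(C)C)C=C
F5 | step 7 | bis(2,4,6-trichlorophenyl) 2-[(2R,3Z,5S)-5-{[(tert-butyldiphenylsilyl)oxy]methyl}-4-hexadecyl-1-methoxy-1-oxohepta-3,6-dien-2-yl]propanedioate | CCCCCCCCCCCCCCCC/C(=C/[C@@H](C(=O)OC)C(C(=O)Oc1c(Cl)cc(Cl)cc1Cl)C(=O)Oc1c(Cl)cc(Cl)cc1Cl)[C@@H](CO[Si](c1ccccc1)(c1ccccc1)C(C)(C)C)C=C
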